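The oxane is numbered O1, C2 (4-hydroxyphenyl), C4 (ring A), C6; C7 and C8 are the side-chain methylenes. Everything rests on forming O1–C6 in the ring-closing step, an acid-catalysed dehydrative SN1′ cyclisation. It exploits the C6–C7–C8 unit that ends at the side-chain aryl ring: with a C6=C7 alkene and a hydroxyl on benzylic C8, ionisation gives one 1-arylallyl cation from both C8 epimers, and the C2 hydroxyl captures it at C6 through a chair in which bulky ring A stays equatorial on C4. One operation closes the ring, sets C6 and erases the C8 mixture. The precursor is an open-chain 1,7-diarylhept-5-ene-1,7-diol.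

Key step: step 10

Step 1
Reactants: 1 2,4,6-trihydroxybenzaldehyde
Product: 2 2,6-dihydroxy-4-methoxybenzaldehyde
Conditions: Me2SO4 (1.05 equiv), K2CO3 (1.1 equiv), acetone, 0 °C to rt
Reagents that add atoms: dimethyl sulfate, COS(=O)(=O)OC
Why: Williamson O-methylation: the 4-hydroxyl, para to the formyl group and neither flanked nor chelated by it, is the most acidic and most accessible phenol, so one equivalent of the hard electrophile should alkylate it first and on oxygen.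

Step 2
Reactants: 2 2,6-dihydroxy-4-methoxybenzaldehyde
Product: 3 2,6-bis(benzyloxy)-4-methoxybenzaldehyde
Conditions: BnBr (2.5 equiv), K2CO3, DMF, 60 °C
Reagents that add atoms: benzyl bromide, BrCc1ccccc1
Why: Williamson benzylation of the two remaining, less reactive phenols is forced with excess bromide in warm DMF, and the benzyl ethers keep the ring A hydroxyls silent until step 11.

Step 3
Reactants: 3 2,6-bis(benzyloxy)-4-methoxybenzaldehyde; 4 (1,3-dioxolan-2-ylmethyl)triphenylphosphonium bromide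
Product: 6 (2E)-3-[2,6-bis(benzyloxy)-4-methoxyphenyl]prop-2-enal, via vinyl dioxolane 5 (not isolated)
Conditions: KOtBu, THF, 0 °C to rt; then 1 M HCl, THF, rt
Reagents that add atoms: water, O
Why: Wittig olefination with the dioxolanylmethyl ylide followed by acid hydrolysis of the acetal is a two-carbon formyl-olefination that cannot over-homologate, and the acid should equilibrate the enal to the (E)-isomer.

Step 4
Reactants: 7 1-[4-(benzyloxy)phenyl]ethanone
Product: 8 {1-[4-(benzyloxy)phenyl]ethenyl}oxy(trimethyl)silane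
Conditions: TMSOTf, Et3N, CH2Cl2, 0 °C
Reagents that add atoms: trimethylsilyl trifluoromethanesulfonate, C[Si](C)(C)OS(=O)(=O)C(F)(F)F
Why: Soft enolisation and O-silylation of the methyl ketone gives the only possible silyl enol ether.

Step 5
Reactants: 6 (2E)-3-[2,6-bis(benzyloxy)-4-methoxyphenyl]prop-2-enal; 8 {1-[4-(benzyloxy)phenyl]ethenyl}oxy(trimethyl)silane
Product: 9 (3R)-3-[2,6-bis(benzyloxy)-4-methoxyphenyl]-5-[4-(benzyloxy)phenyl]-5-oxopentanal
Conditions: (2S,5S)-5-benzyl-2-tert-butyl-3-methylimidazolidin-4-one (20 mol%), 2,4-dinitrobenzoic acid (20 mol%), t-BuOH/i-PrOH (5:1), −20 to 0 °C; aqueous work-up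
Reagents that add atoms: none
Why: Organocatalytic Mukaiyama–Michael addition: the enal reacts as its (E)-iminium ion, whose face syn to the benzyl group of the catalyst is shielded, so the silyl enol ether should add 1,4 to the open face of the β-carbon and set the (R)-centre that becomes C4.

Step 6
Reactants: 10 1-[4-(benzyloxy)phenyl]-2-bromoethanone
Product: 12 1-[4-(benzyloxy)phenyl]-2-(triphenyl-λ5-phosphanylidene)ethanone, via phosphonium bromide 11 (not isolated)
Conditions: PPh3, toluene, rt; then 2 M NaOH (aq), CH2Cl2, rt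
Reagents that add atoms: triphenylphosphine, c1ccc(P(c2ccccc2)c2ccccc2)cc1
Why: SN2 quaternisation of the phosphine by the α-bromo ketone and deprotonation of the acidic salt give the ketone-stabilised ylide.

Step 7
Reactants: 9 (3R)-3-[2,6-bis(benzyloxy)-4-methoxyphenyl]-5-[4-(benzyloxy)phenyl]-5-oxopentanal; 12 1-[4-(benzyloxy)phenyl]-2-(triphenyl-λ5-phosphanylidene)ethanone
Product: 13 (2E,5R)-5-[2,6-bis(benzyloxy)-4-methoxyphenyl]-1,7-bis[4-(benzyloxy)phenyl]hept-2-ene-1,7-dione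
Conditions: CH2Cl2, rt to 40 °C
Reagents that add atoms: none
Why: Wittig olefination with a stabilised ylide is selective for the aldehyde over the aryl ketone and for the (E)-enone, and the stereocentre, β to both carbonyl groups, cannot epimerise.

Step 8
Reactants: 13 (2E,5R)-5-[2,6-bis(benzyloxy)-4-methoxyphenyl]-1,7-bis[4-(benzyloxy)phenyl]hept-2-ene-1,7-dione
Product: 14 (2E,5R)-5-[3-acetyl-2,6-bis(benzyloxy)-4-methoxyphenyl]-1,7-bis[4-(benzyloxy)phenyl]hept-2-ene-1,7-dione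
Conditions: Ac2O (1.5 equiv), Sc(OTf)3 (10 mol%), MeNO2, 0 °C to rt
Reagents that add atoms: acetic anhydride, CC(=O)OC(C)=O
Why: Friedel–Crafts acylation: the 1,3,5-trioxygenated ring A is by far the most nucleophilic arene (both benzyloxyphenyl rings are deactivated by their carbonyl groups), its two free positions are equivalent, and no ionisable benzylic C–O bond exists yet, so catalytic Lewis acid should give a single monoacetyl product.

Step 9
Reactants: 14 (2E,5R)-5-[3-acetyl-2,6-bis(benzyloxy)-4-methoxyphenyl]-1,7-bis[4-(benzyloxy)phenyl]hept-2-ene-1,7-dione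
Product: 15 (1R,3R,5E)-3-[3-acetyl-2,6-bis(benzyloxy)-4-methoxyphenyl]-1,7-bis[4-(benzyloxy)phenyl]hept-5-ene-1,7-diol (both C7 epimers)
Conditions: (S)-2-methyl-CBS-oxazaborolidine (30 mol%), BH3·SMe2 (2.2 equiv), THF, −30 °C; MeOH quench, NaHCO3 work-up, used crude
Reagents that add atoms: none
Why: CBS reduction: the (S)-catalyst should give the (R)-benzylic alcohol (future C2) from the aryl alkyl ketone under catalyst control, the enone is reduced 1,2 to a carbinol (future C8) whose configuration is irrelevant because step 10 erases it, and the acetyl group, twisted between two ortho alkoxy groups, should be too hindered to react.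

Step 10
Reactants: 15 (1R,3R,5E)-3-[3-acetyl-2,6-bis(benzyloxy)-4-methoxyphenyl]-1,7-bis[4-(benzyloxy)phenyl]hept-5-ene-1,7-diol (both C7 epimers)
Product: 16 1-{2,4-bis(benzyloxy)-3-[(2R,4R,6R)-2-[4-(benzyloxy)phenyl]-6-{(E)-2-[4-(benzyloxy)phenyl]ethenyl}oxan-4-yl]-6-methoxyphenyl}ethanone
Conditions: camphor-10-sulfonic acid (2 mol%), 4 Å MS, CH2Cl2, −20 to 0 °C; Et3N quench
Reagents that add atoms: none
Why: Acid ionises only the doubly activated (allylic and 4-alkoxybenzylic) C8 carbinol, both epimers giving the same (E)-1-arylallyl cation over C6–C8; the C2 hydroxyl adds to the C6 terminus and the alkene moves to C7=C8 (dehydrative SN1′ cyclisation). The closest known reaction type is the Brønsted- or Lewis-acid-catalysed cyclisation of ζ-hydroxy allylic alcohols to 2-alkenyl tetrahydropyrans. The oxane closes in a 6-exo-trig mode, since attack at C8 would need an eight-membered ring. C6 is set by the existing C2 and C4 centres: in the chair-like transition state the di-ortho-substituted ring A stays equatorial on C4, the C2 aryl is then axial, and the styryl terminus takes the equatorial site to avoid a 1,3-diaxial clash with it, which gives the 2,6-trans, 4,6-cis isomer. The step needs chemoselective ionisation (C8 carbinol, not the C2 carbinol or the C2–O bond of the product), which the extra allylic stabilisation, low temperature and catalytic acid should secure, and facial selectivity at C6, which the same conformational bias should secure under kinetic and, if the closure reverses, thermodynamic control.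

Step 11
Reactants: 16 1-{2,4-bis(benzyloxy)-3-[(2R,4R,6R)-2-[4-(benzyloxy)phenyl]-6-{(E)-2-[4-(benzyloxy)phenyl]ethenyl}oxan-4-yl]-6-methoxyphenyl}ethanone
Product: 17 1-{2,4-dihydroxy-3-[(2R,4R,6S)-2-(4-hydroxyphenyl)-6-[2-(4-hydroxyphenyl)ethyl]oxan-4-yl]-6-methoxyphenyl}ethanone
Conditions: H2 (1 atm), 10% Pd/C, EtOAc/EtOH (1:1), rt, stopped at full debenzylation
Reagents that add atoms: none
Why: Heterogeneous hydrogenation saturates the styrenyl alkene and hydrogenolyses the four aryl benzyl ethers under neutral conditions that the hindered aryl ketone and the cyclic benzylic ether at C2 should survive; no stereocentre is touched (the C6 descriptor changes from R to S through CIP priorities only).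

Step 12
Reactants: 17 1-{2,4-dihydroxy-3-[(2R,4R,6S)-2-(4-hydroxyphenyl)-6-[2-(4-hydroxyphenyl)ethyl]oxan-4-yl]-6-methoxyphenyl}ethanone; 18 4-hydroxybenzaldehyde
Product: 19 (2E)-1-{2,4-dihydroxy-3-[(2R,4R,6S)-2-(4-hydroxyphenyl)-6-[2-(4-hydroxyphenyl)ethyl]oxan-4-yl]-6-methoxyphenyl}-3-(4-hydroxyphenyl)prop-2-en-1-one
Conditions: KOH (50% aq., large excess), EtOH, rt, argon; then ice/AcOH to pH 6
Reagents that add atoms: none
Why: Claisen–Schmidt condensation (aldol addition, then E1cB dehydration) of the methyl ketone with the aldehyde should give the thermodynamically favoured (E)-enone with the phenols masked in situ as phenoxides, and neutralisation to pH 6 avoids acid that could ionise the C2–O bond.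

Compound list
1 | 2,4,6-trihydroxybenzaldehyde | O=Cc1c(O)cc(O)cc1O | starting material
2 | 2,6-dihydroxy-4-methoxybenzaldehyde | COc1cc(O)c(C=O)c(O)c1 | intermediate
3 | 2,6-bis(benzyloxy)-4-methoxybenzaldehyde | COc1cc(OCc2ccccc2)c(C=O)c(OCc2ccccc2)c1 | intermediate
4 | (1,3-dioxolan-2-ylmethyl)triphenylphosphonium bromide | [Br-].C1COC(C[P+](c2ccccc2)(c2ccccc2)c2ccccc2)O1 | starting material
5 | 2-{2-[2,6-bis(benzyloxy)-4-methoxyphenyl]ethenyl}-1,3-dioxolane (E/Z mixture) | COc1cc(OCc2ccccc2)c(C=CC2OCCO2)c(OCc2ccccc2)c1 | intermediate (not isolated)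
6 | (2E)-3-[2,6-bis(benzyloxy)-4-methoxyphenyl]prop-2-enal | COc1cc(OCc2ccccc2)c(/C=C/C=O)c(OCc2ccccc2)c1 | intermediate
7 | 1-[4-(benzyloxy)phenyl]ethanone | CC(=O)c1ccc(OCc2ccccc2)cc1 | starting material
8 | {1-[4-(benzyloxy)phenyl]ethenyl}oxy(trimethyl)silane | C=C(O[Si](C)(C)C)c1ccc(OCc2ccccc2)cc1 | intermediate
9 | (3R)-3-[2,6-bis(benzyloxy)-4-methoxyphenyl]-5-[4-(benzyloxy)phenyl]-5-oxopentanal | O=C(C[C@H](c1c(OCc2ccccc2)cc(OC)cc1OCc1ccccc1)CC=O)c1ccc(OCc2ccccc2)cc1 | intermediate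
10 | 1-[4-(benzyloxy)phenyl]-2-bromoethanone | O=C(CBr)c1ccc(OCc2ccccc2)cc1 | starting material
11 | {2-[4-(benzyloxy)phenyl]-2-oxoethyl}triphenylphosphonium bromide | [Br-].O=C(C[P+](c1ccccc1)(c1ccccc1)c1ccccc1)c1ccc(OCc2ccccc2)cc1 | intermediate (not isolated)
12 | 1-[4-(benzyloxy)phenyl]-2-(triphenyl-λ5-phosphanylidene)ethanone | O=C(C=P(c1ccccc1)(c1ccccc1)c1ccccc1)c1ccc(OCc2ccccc2)cc1 | intermediate
13 | (2E,5R)-5-[2,6-bis(benzyloxy)-4-methoxyphenyl]-1,7-bis[4-(benzyloxy)phenyl]hept-2-ene-1,7-dione | O=C(C[C@H](c1c(OCc2ccccc2)cc(OC)cc1OCc1ccccc1)C/C=C/C(=O)c1ccc(OCc2ccccc2)cc1)c1ccc(OCc2ccccc2)cc1 | intermediate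
14 | (2E,5R)-5-[3-acetyl-2,6-bis(benzyloxy)-4-methoxyphenyl]-1,7-bis[4-(benzyloxy)phenyl]hept-2-ene-1,7-dione | O=C(C[C@H](c1c(OCc2ccccc2)cc(OC)c(C(C)=O)c1OCc1ccccc1)C/C=C/C(=O)c1ccc(OCc2ccccc2)cc1)c1ccc(OCc2ccccc2)cc1 | intermediate
15 | (1R,3R,5E)-3-[3-acetyl-2,6-bis(benzyloxy)-4-methoxyphenyl]-1,7-bis[4-(benzyloxy)phenyl]hept-5-ene-1,7-diol (both C7 epimers) | O[C@@H](c1ccc(OCc2ccccc2)cc1)C[C@H](c1c(OCc2ccccc2)cc(OC)c(C(C)=O)c1OCc1ccccc1)C/C=C/C(O)c1ccc(OCc2ccccc2)cc1 | intermediate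
16 | 1-{2,4-bis(benzyloxy)-3-[(2R,4R,6R)-2-[4-(benzyloxy)phenyl]-6-{(E)-2-[4-(benzyloxy)phenyl]ethenyl}oxan-4-yl]-6-methoxyphenyl}ethanone | COc1cc(OCc2ccccc2)c([C@@H]2C[C@H](/C=C/c3ccc(OCc4ccccc4)cc3)O[C@@H](c3ccc(OCc4ccccc4)cc3)C2)c(OCc2ccccc2)c1C(C)=O | intermediate
17 | 1-{2,4-dihydroxy-3-[(2R,4R,6S)-2-(4-hydroxyphenyl)-6-[2-(4-hydroxyphenyl)ethyl]oxan-4-yl]-6-methoxyphenyl}ethanone | COc1cc(O)c([C@@H]2C[C@H](CCc3ccc(O)cc3)O[C@@H](c3ccc(O)cc3)C2)c(O)c1C(C)=O | intermediate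
18 | 4-hydroxybenzaldehyde | O=Cc1ccc(O)cc1 | starting material
19 | (2E)-1-{2,4-dihydroxy-3-[(2R,4R,6S)-2-(4-hydroxyphenyl)-6-[2-(4-hydroxyphenyl)ethyl]oxan-4-yl]-6-methoxyphenyl}-3-(4-hydroxyphenyl)prop-2-en-1-one | COc1cc(O)c([C@@H]2C[C@H](CCc3ccc(O)cc3)O[C@@H](c3ccc(O)cc3)C2)c(O)c1C(=O)/C=C/c1ccc(O)cc1 | target

Total step count: 12. Longest linear sequence: 10 steps (1, 2, 3, 5, 7, 8, 9, 10, 11, 12).

Steps most likely to fail

1. Step 5. The iminium ion of an electron-rich, di-ortho-substituted cinnamaldehyde may be too weak an electrophile, so that protodesilylation of 8 outruns addition or facial control erodes. Fallback, from 7 and 6 back to 9: ketone 7 is C-acylated (NaH, diallyl carbonate) to allyl 3-[4-(benzyloxy)phenyl]-3-oxopropanoate F1. This more acidic pronucleophile is added to enal 6 under (S)-α,α-diphenylprolinol trimethylsilyl ether and benzoic acid in toluene, an iminium-catalysed Michael addition that should shield the same face. The adduct is allyl (3R)-2-[4-(benzyloxy)benzoyl]-3-[2,6-bis(benzyloxy)-4-methoxyphenyl]-5-oxopentanoate F2 (C2 epimers). Deallylation with decarboxylation (Pd(PPh3)4, HCO2H, Et3N, THF) returns 9.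

2. Step 9. Chemoselectivity may be lost through hydride attack on the hindered acetyl group or conjugate reduction of the enone. Fallback, from 13 back to 16: the acetyl group is introduced only after the hydride step, with bromine as a placeholder.
 - Ring A of 13 is brominated (NBS, MeCN, 0 °C) to (2E,5R)-5-[2,6-bis(benzyloxy)-3-bromo-4-methoxyphenyl]-1,7-bis[4-(benzyloxy)phenyl]hept-2-ene-1,7-dione F3.
 - The CBS reduction of step 9 gives (1R,3R,5E)-3-[2,6-bis(benzyloxy)-3-bromo-4-methoxyphenyl]-1,7-bis[4-(benzyloxy)phenyl]hept-5-ene-1,7-diol F4.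
 - The cyclisation of step 10 gives (2R,4R,6R)-4-[2,6-bis(benzyloxy)-3-bromo-4-methoxyphenyl]-2-[4-(benzyloxy)phenyl]-6-{(E)-2-[4-(benzyloxy)phenyl]ethenyl}oxane F5.
 - Stille coupling with tributyl(1-ethoxyvinyl)stannane (Pd(P(t-Bu)3)2, CsF, dioxane, 90 °C) gives (2R,4R,6R)-4-[2,6-bis(benzyloxy)-3-(1-ethoxyethenyl)-4-methoxyphenyl]-2-[4-(benzyloxy)phenyl]-6-{(E)-2-[4-(benzyloxy)phenyl]ethenyl}oxane F6.
 - Brief hydrolysis of the enol ether with cold aqueous oxalic acid returns 16.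

3. Step 12. Enolisation of a polyphenoxide ketone and addition to the phenoxide of 18 may stall, and long exposure to base may drive chalcone-to-flavanone isomerisation. Fallback, from 17 back to 19: the three non-chelated phenols are allylated (allyl bromide, K2CO3, acetone) to 1-{2-hydroxy-6-methoxy-4-(prop-2-en-1-yloxy)-3-[(2R,4R,6S)-2-[4-(prop-2-en-1-yloxy)phenyl]-6-{2-[4-(prop-2-en-1-yloxy)phenyl]ethyl}oxan-4-yl]phenyl}ethanone F7. Claisen–Schmidt condensation with commercial 4-(prop-2-en-1-yloxy)benzaldehyde (KOH, EtOH) gives (2E)-1-{2-hydroxy-6-methoxy-4-(prop-2-en-1-yloxy)-3-[(2R,4R,6S)-2-[4-(prop-2-en-1-yloxy)phenyl]-6-{2-[4-(prop-2-en-1-yloxy)phenyl]ethyl}oxan-4-yl]phenyl}-3-[4-(prop-2-en-1-yloxy)phenyl]prop-2-en-1-one F8. Neutral deallylation (Pd(PPh3)4, K2CO3, MeOH, rt) returns 19 without hydrogen or acid.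

Further compounds
F1 | step 5 | allyl 3-[4-(benzyloxy)phenyl]-3-oxopropanoate | C=CCOC(=O)CC(=O)c1ccc(OCc2ccccc2)cc1
F2 | step 5 | allyl (3R)-2-[4-(benzyloxy)benzoyl]-3-[2,6-bis(benzyloxy)-4-methoxyphenyl]-5-oxopentanoate (C2 epimers) | O=C(C(C(=O)OCC=C)[C@H](c1c(OCc2ccccc2)cc(OC)cc1OCc1ccccc1)CC=O)c1ccc(OCc2ccccc2)cc1
F3 | step 9 | (2E,5R)-5-[2,6-bis(benzyloxy)-3-bromo-4-methoxyphenyl]-1,7-bis[4-(benzyloxy)phenyl]hept-2-ene-1,7-dione | O=C(C[C@H](c1c(OCc2ccccc2)cc(OC)c(Br)c1OCc1ccccc1)C/C=C/C(=O)c1ccc(OCc2ccccc2)cc1)c1ccc(OCc2ccccc2)cc1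
F4 | step 9 | (1R,3R,5E)-3-[2,6-bis(benzyloxy)-3-bromo-4-methoxyphenyl]-1,7-bis[4-(benzyloxy)phenyl]hept-5-ene-1,7-diol (both C7 epimers) | O[C@@H](c1ccc(OCc2ccccc2)cc1)C[C@H](c1c(OCc2ccccc2)cc(OC)c(Br)c1OCc1ccccc1)C/C=C/C(O)c1ccc(OCc2ccccc2)cc1
F5 | step 9 | (2R,4R,6R)-4-[2,6-bis(benzyloxy)-3-bromo-4-methoxyphenyl]-2-[4-(benzyloxy)phenyl]-6-{(E)-2-[4-(benzyloxy)phenyl]ethenyl}oxane | COc1cc(OCc2ccccc2)c([C@@H]2C[C@H](/C=C/c3ccc(OCc4ccccc4)cc3)O[C@@H](c3ccc(OCc4ccccc4)cc3)C2)c(OCc2ccccc2)c1Br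
F6 | step 9 | (2R,4R,6R)-4-[2,6-bis(benzyloxy)-3-(1-ethoxyethenyl)-4-methoxyphenyl]-2-[4-(benzyloxy)phenyl]-6-{(E)-2-[4-(benzyloxy)phenyl]ethenyl}oxane | COc1cc(OCc2ccccc2)c([C@@H]2C[C@H](/C=C/c3ccc(OCc4ccccc4)cc3)O[C@@H](c3ccc(OCc4ccccc4)cc3)C2)c(OCc2ccccc2)c1C(=C)OCC
F7 | step 12 | 1-{2-hydroxy-6-methoxy-4-(prop-2-en-1-yloxy)-3-[(2R,4R,6S)-2-[4-(prop-2-en-1-yloxy)phenyl]-6-{2-[4-(prop-2-en-1-yloxy)phenyl]ethyl}oxan-4-yl]phenyl}ethanone | COc1cc(OCC=C)c([C@@H]2C[C@H](CCc3ccc(OCC=C)cc3)O[C@@H](c3ccc(OCC=C)cc3)C2)c(O)c1C(C)=O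
F8 | step 12 | (2E)-1-{2-hydroxy-6-methoxy-4-(prop-2-en-1-yloxy)-3-[(2R,4R,6S)-2-[4-(prop-2-en-1-yloxy)phenyl]-6-{2-[4-(prop-2-en-1-yloxy)phenyl]ethyl}oxan-4-yl]phenyl}-3-[4-(prop-2-en-1-yloxy)phenyl]prop-2-en-1-one | COc1cc(OCC=C)c([C@@H]2C[C@H](CCc3ccc(OCC=C)cc3)O[C@@H](c3ccc(OCC=C)cc3)C2)c(O)c1C(=O)/C=C/c1ccc(OCC=C)cc1
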